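**Retrosynthetic overview**
- **Feature:** the C4''-OH lies 1,4 to the benzylic C1'' on C8 of ring A. The unit C1''–C2''–C3''–C4''–O is therefore treated as a hydrogenolysed 2-aryl-tetrahydrofuran, with C2'' (prenyl) and C3'' (methyl) as the trans 3,4-substituents of a γ-butyrolactone.
- **Disconnections:** C2–C1' by catalytic asymmetric conjugate arylation of an 8-alkylchromone; O1–C2 of ring C by enaminone closure on the phenol next to the chain; C1''–O by ionic reduction; C8–C1'' by Lewis-acid C-arylation of a lactol with phloroacetophenone; C2''–prenyl by lactone enolate alkylation.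
- **Ring order:** the tetrahydrofuran is bought as the lactone, kept through step 3 and opened in step 4. Ring A is bought, ring C is closed in step 8, and ring B is attached in step 11.

Key step: step 3

Remark: C1''–C4'' number the side chain outward from ring A; lactone 1 is assumed purchasable in enantiopure form; the side-chain hydroxyl travels as a TBS ether, because an alkyl MOM ether would need harsher acid at the end than the aryl MOM ethers.

Step 1
Reactants: 1 (S)-4-methyldihydrofuran-2(3H)-one; 2 prenyl bromide
Product: 4 (3S,4S)-4-methyl-3-(3-methylbut-2-en-1-yl)dihydrofuran-2(3H)-one, via lithium enolate 3 (not isolated)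
Conditions: LiN(i-Pr)2 (1.05 equiv), THF, −78 °C; then 2 (1.2 equiv), DMPU (2 equiv), −78 → −40 °C
Reagents that add atoms: prenyl bromide 2, CC(C)=CCBr
Why: Kinetic lithium enolate alkylation of a β-substituted γ-butyrolactone, in which the allylic bromide approaches the flat enolate on the face away from the C4 methyl group and so sets C3 (future C2'') trans to C4 (future C3''), any cis isomer being removable by chromatography.

Step 2
Reactants: 4 (3S,4S)-4-methyl-3-prenylbutyrolactone
Product: 6 (3S,4S)-4-methyl-3-(3-methylbut-2-en-1-yl)tetrahydrofuran-2-ol (anomer mixture), via aluminium hemiacetal 5 (not isolated)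
Conditions: i-Bu2AlH (1.1 equiv), CH2Cl2, −78 °C; aq. potassium sodium tartrate
Reagents that add atoms: none
Why: Partial hydride reduction of a lactone halts at the tetrahedral aluminium hemiacetal at low temperature and releases the lactol on hydrolysis, leaving the alkene and both stereocentres untouched, while the anomeric centre is of no consequence.

Step 3
Reactants: 6 trans-lactol; 7 2,4,6-trihydroxyacetophenone
Product: 9 1-{2,4,6-trihydroxy-3-[(3S,4S)-4-methyl-3-prenyltetrahydrofuran-2-yl]phenyl}ethanone (C1'' epimers), via 4-O-aryl acetal 8 (not isolated)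
Conditions: Sc(OTf)3 (10 mol %), 7 (1.2 equiv), 4 Å molecular sieves, MeCN, −20 °C → rt
Reagents that add atoms: none
Why: Sc(OTf)3 ionises the lactol to a five-membered cyclic oxocarbenium ion, which the unchelated 4-OH of 7 captures reversibly (acetal 8) and the neighbouring ring carbon captures irreversibly, rearomatisation leaving the aryl–C1'' bond. The closest known reaction type is the Friedel–Crafts aryl C-glycosylation (O-to-C glycoside rearrangement) of phloroacetophenone-type phenols with lactol or 1-O-acyl donors. No ring is closed, since the tetrahydrofuran comes intact from 6 and only stores the C4'' oxygen. The new centre C1'' should form mainly trans to the C2'' prenyl group by approach anti to it, but it is left uncontrolled because step 4 turns it into a methylene. The step needs mono C-arylation: C3 and C5 of 7 are equivalent so only one mono-adduct exists, the acetyl group and the bulky new substituent slow a second substitution, a lactol ionises under far weaker acid than the benzylic ether of 9, and any C1''–O ionisation is undone by 5-exo re-closure of the C4'' hydroxyl before a second di-ortho-substituted arene can reach the crowded C1''. Catalytic acid and low temperature keep the oxocarbenium ion from shedding the C2'' proton, and the prenyl alkene could reach C1'' only through a four-membered ring or an anti-Markovnikov five-membered closure.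

Step 4
Reactants: 9 C-furanosyl phloroacetophenone
Product: 10 1-{2,4,6-trihydroxy-3-[(2R,3S)-4-hydroxy-3-methyl-2-prenylbutyl]phenyl}ethanone
Conditions: Et3SiH (5 equiv), CF3CO2H (10 equiv), CH2Cl2, −20 → 0 °C; then NaHCO3, MeOH–H2O
Reagents that add atoms: none
Why: Ionic hydrogenolysis (silane plus Brønsted acid) of an electron-rich benzylic ether, in which protonation of the ring oxygen lets the ortho, ortho' and para hydroxyls expel the C4'' alcohol and the large excess of silane traps the C1'' cation before it can lose the C2'' proton, while the doubly hydrogen-bonded vinylogous-acid carbonyl and the trisubstituted alkene, which need stronger acid or higher temperature for ionic hydrogenation, should survive dilute acid below 0 °C.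

Step 5
Reactants: 10 3-alkylphloroacetophenone
Product: 11 1-{2-hydroxy-3-[(2R,3S)-4-hydroxy-3-methyl-2-prenylbutyl]-4,6-bis(methoxymethoxy)phenyl}ethanone
Conditions: MOMCl (2.2 equiv), i-Pr2NEt (3 equiv), CH2Cl2, 0 °C
Reagents that add atoms: chloromethyl methyl ether (MOMCl), COCCl
Why: Amine-base O-alkylation of the acidic phenols, in which the unchelated 4-OH reacts first and then the 6-OH flanked by a ring hydrogen, whereas the 2-OH, buttressed by the branched chain and locked in the hydrogen bond to the acetyl oxygen, stays free and the neutral primary alcohol is much slower than the phenoxides, the isomer with a free 6-OH being removed by chromatography.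

Step 6
Reactants: 11 bis-MOM acetophenone with free primary alcohol
Product: 12 1-{3-[(2R,3S)-4-(tert-butyldimethylsilyloxy)-3-methyl-2-prenylbutyl]-2-hydroxy-4,6-bis(methoxymethoxy)phenyl}ethanone
Conditions: TBSCl (1.2 equiv), imidazole (2.5 equiv), CH2Cl2, 0 °C → rt
Reagents that add atoms: tert-butyldimethylsilyl chloride (TBSCl), CC(C)(C)[Si](C)(C)Cl
Why: Imidazole-promoted silylation takes the unhindered primary alcohol and leaves the hindered chelated phenol alone, giving a group that falls under the same mild acid as the aryl MOM ethers.

Step 7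
Reactants: 12 protected acetophenone
Product: 13 (E)-enaminone of 12
Conditions: Me2NCH(OMe)2 (4 equiv), toluene, 85 °C
Reagents that add atoms: N,N-dimethylformamide dimethyl acetal, COC(OC)N(C)C
Why: Condensation of a methyl ketone with an amide acetal (enaminone synthesis) is established for 2-hydroxy-4,6-dialkoxyacetophenones because the reacting methyl group lies outside the crowded ring, and MOM, TBS, alkene and stereocentres are inert to the weakly basic medium.

Step 8
Reactants: 13 enaminone
Product: 14 8-[(2R,3S)-4-(tert-butyldimethylsilyloxy)-3-methyl-2-prenylbutyl]-5,7-bis(methoxymethoxy)-4H-chromen-4-one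
Conditions: AcOH (10 equiv), toluene, 60 °C
Reagents that add atoms: none
Why: Acid-promoted addition–elimination, in which the only free phenol adds 6-endo-trig to the protonated enaminone and dimethylamine leaves, closes ring C through O1–C2 so that the chain sits on C8, a carboxylic acid being strong enough for this yet too weak to strip aryl MOM or primary TBS ethers.

Step 9
Reactants: 15 4-bromoresorcinol
Product: 16 1-bromo-2,4-bis(methoxymethoxy)benzene
Conditions: MOMCl (2.5 equiv), i-Pr2NEt (3.5 equiv), CH2Cl2, 0 °C → rt
Reagents that add atoms: chloromethyl methyl ether (MOMCl), COCCl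
Why: Routine amine-base O-alkylation of two unchelated phenols, with the aryl bromide as a spectator.

Step 10
Reactants: 16 1-bromo-2,4-bis(methoxymethoxy)benzene
Product: 19 2,4-bis(methoxymethoxy)phenylboronic acid, via aryllithium 17 (not isolated), via lithium aryltriisopropoxyborate 18 (not isolated)
Conditions: n-BuLi (1.1 equiv), THF, −78 °C; B(Oi-Pr)3 (1.5 equiv), −78 °C → rt; aq. NH4Cl
Reagents that add atoms: triisopropyl borate, CC(C)OB(OC(C)C)OC(C)C; water, O
Why: Bromine–lithium exchange outruns any directed ortho-lithiation at −78 °C, the borate ester traps the aryllithium as the ate complex, and nearly neutral hydrolysis frees the boronic acid without harming the MOM ethers.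

Step 11
Reactants: 14 8-alkylchromone; 19 2,4-bis(methoxymethoxy)phenylboronic acid
Product: 20 (2S)-2-[2,4-bis(methoxymethoxy)phenyl]-8-[(2R,3S)-4-(tert-butyldimethylsilyloxy)-3-methyl-2-prenylbutyl]-5,7-bis(methoxymethoxy)chroman-4-one
Conditions: [Rh(OH)(cod)]2 (2.5 mol %), (S)-(6,6'-dimethoxybiphenyl-2,2'-diyl)bis[bis(3,4,5-trifluorophenyl)phosphine] (6 mol %), 19 (3 equiv, in portions), toluene–H2O (20:1), 30–40 °C
Reagents that add atoms: none
Why: Hayashi–Miyaura asymmetric 1,4-addition of an arylboronic acid to a chromone, a known entry to flavanones, in which the aryl complex of monovalent rhodium formed by transmetalation adds across C2=C3 on the enantioface left open by the chiral bisphosphine and water protonates the oxa-π-allyl rhodium, so that C2 is set by the catalyst and not by the remote chain, the (S)-ligand being chosen because its sense of induction on 2-cyclohexenone maps onto 2S here (the antipode is equally available should the sense prove reversed), while the base-free, water-poor medium suppresses retro-oxa-Michael opening.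

Step 12
Reactants: 20 protected (2S)-flavanone
Product: 21 CNP0262638.1, (2S)-2-(2,4-dihydroxyphenyl)-5,7-dihydroxy-8-[(2R,3S)-4-hydroxy-3-methyl-2-(3-methylbut-2-en-1-yl)butyl]chroman-4-one
Conditions: HCl (about 1 M in MeOH), MeOH–THF, 25 → 40 °C
Reagents that add atoms: none
Why: Acid-catalysed acetal exchange with methanol removes the four aryl MOM ethers and solvolyses the primary silyl ether in one operation, the low acid strength and temperature being chosen so that neither opening of the C2–O1 bond (which would epimerise C2 or move the chain to C6) nor addition to the alkene sets in.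

**Compound list**
1 | (S)-4-methyldihydrofuran-2(3H)-one | O=C1C[C@H](C)CO1 | starting material
2 | prenyl bromide (1-bromo-3-methylbut-2-ene) | CC(C)=CCBr | starting material
3 | lithium enolate of 1 | [Li]OC1=C[C@H](C)CO1 | intermediate (not isolated)
4 | (3S,4S)-4-methyl-3-(3-methylbut-2-en-1-yl)dihydrofuran-2(3H)-one | CC(C)=CC[C@H](C1=O)[C@H](C)CO1 | intermediate
5 | diisobutylaluminium hemiacetal of 4 | CC(C)=CC[C@H](C1O[Al](CC(C)C)CC(C)C)[C@H](C)CO1 | intermediate (not isolated)
6 | (3S,4S)-4-methyl-3-(3-methylbut-2-en-1-yl)tetrahydrofuran-2-ol, anomer mixture | CC(C)=CC[C@H](C1O)[C@H](C)CO1 | intermediate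
7 | 2,4,6-trihydroxyacetophenone | CC(=O)c1c(O)cc(O)cc1O | starting material
8 | 4-O-[(3S,4S)-4-methyl-3-prenyltetrahydrofuran-2-yl]phloroacetophenone | CC(C)=CC[C@H](C1Oc2cc(O)c(C(C)=O)c(O)c2)[C@H](C)CO1 | intermediate (not isolated)
9 | 1-{2,4,6-trihydroxy-3-[(3S,4S)-4-methyl-3-prenyltetrahydrofuran-2-yl]phenyl}ethanone, C1'' epimers | CC(C)=CC[C@H](C1c2c(O)cc(O)c(C(C)=O)c2O)[C@H](C)CO1 | intermediate
10 | 1-{2,4,6-trihydroxy-3-[(2R,3S)-4-hydroxy-3-methyl-2-prenylbutyl]phenyl}ethanone | CC(C)=CC[C@H](Cc1c(O)cc(O)c(C(C)=O)c1O)[C@H](C)CO | intermediate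
11 | 1-{2-hydroxy-3-[(2R,3S)-4-hydroxy-3-methyl-2-prenylbutyl]-4,6-bis(methoxymethoxy)phenyl}ethanone | CC(C)=CC[C@H](Cc1c(OCOC)cc(OCOC)c(C(C)=O)c1O)[C@H](C)CO | intermediate
12 | TBS ether of 11 | CC(C)=CC[C@H](Cc1c(OCOC)cc(OCOC)c(C(C)=O)c1O)[C@H](C)CO[Si](C)(C)C(C)(C)C | intermediate
13 | (E)-3-(dimethylamino)prop-2-en-1-one (enaminone) derived from 12 | CC(C)=CC[C@H](Cc1c(OCOC)cc(OCOC)c(C(=O)/C=C/N(C)C)c1O)[C@H](C)CO[Si](C)(C)C(C)(C)C | intermediate
14 | 8-[(2R,3S)-4-(TBS-oxy)-3-methyl-2-prenylbutyl]-5,7-bis(methoxymethoxy)-4H-chromen-4-one | CC(C)=CC[C@H](Cc1c(OCOC)cc(OCOC)c2c1OC=CC2=O)[C@H](C)CO[Si](C)(C)C(C)(C)C | intermediate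
15 | 4-bromoresorcinol | Oc1ccc(Br)c(O)c1 | starting material
16 | 1-bromo-2,4-bis(methoxymethoxy)benzene | COCOc1ccc(Br)c(OCOC)c1 | intermediate
17 | 2,4-bis(methoxymethoxy)phenyllithium | COCOc1ccc([Li])c(OCOC)c1 | intermediate (not isolated)
18 | lithium [2,4-bis(methoxymethoxy)phenyl]triisopropoxyborate | [Li+].COCOc1ccc([B-](OC(C)C)(OC(C)C)OC(C)C)c(OCOC)c1 | intermediate (not isolated)
19 | 2,4-bis(methoxymethoxy)phenylboronic acid | COCOc1ccc(B(O)O)c(OCOC)c1 | intermediate
20 | protected (2S)-flavanone (four aryl MOM ethers, one TBS ether) | CC(C)=CC[C@H](Cc1c(OCOC)cc(OCOC)c2c1O[C@H](c1ccc(OCOC)cc1OCOC)CC2=O)[C@H](C)CO[Si](C)(C)C(C)(C)C | intermediate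
21 | CNP0262638.1 | CC(C)=CC[C@H](Cc1c(O)cc(O)c2c1O[C@H](c1ccc(O)cc1O)CC2=O)[C@H](C)CO | target

**Total step count:** 12. **Longest linear sequence:** 10 (steps 1–8, 11, 12).

**Steps most likely to fail**

**Step 3.**
- What may go wrong: the first-formed adduct may re-ionise at C1'' and be consumed by a second arene. A second furanosylation may occur at C5. The oxocarbenium ion may also lose the C2'' proton, which would erode the trans relationship.
- Fallback, from 6 back to 9, forming the C–C bond by an anion instead of a cation:
  - Phloroglucinol is converted (MOMCl, NaH, DMF) into 1,3,5-tris(methoxymethoxy)benzene F1.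
  - F1 is lithiated between two MOM-oxy groups (n-BuLi, THF, 0 °C) and tempered with MgBr2·OEt2. It is then added in excess to lactol 6, which reacts through its open hydroxy-aldehyde form, to give (2S,3S)-3-methyl-2-prenyl-1-[2,4,6-tris(methoxymethoxy)phenyl]butane-1,4-diol F2.
  - Selective tosylation of the primary hydroxyl, then 5-exo-tet closure by the benzylic alkoxide (TsCl, Et3N, DMAP; then t-BuOK), gives the tris-MOM 2-aryl-tetrahydrofuran F3.
  - A second directed lithiation, quenched with N-methoxy-N-methylacetamide, installs the acetyl group in the tris-MOM C-furanosyl acetophenone F4.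
  - Brief treatment with methanolic HCl removes the three MOM groups and returns 9.

**Step 4.**
- What may go wrong: hydride capture of the C1'' cation may be too slow. That would allow loss of the C2'' proton with scrambling of that centre. Forcing the reaction may cause ionic hydrogenation of the alkene or of the acetyl group.
- Fallback, from 9 back to 10, by thiolysis and then radical desulfurisation:
  - The ring is opened with thiophenol (5 equiv) and catalytic CF3CO2H in CH2Cl2 at −20 °C under argon. This is the type of acid thiolysis used on benzylic positions next to phloroglucinol rings. The soft, fast nucleophile gives the C1''-phenylsulfanyl derivative of 10 F5, with the C4'' alcohol free.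
  - The C–S bond is then cleaved homolytically (Bu3SnH, AIBN, toluene, 80 °C). These conditions touch neither ketone, alkene nor C2'', and the benzylic radical has no feasible cyclisation onto the prenyl group.

**Step 11.**
- What may go wrong: the electron-rich ortho-alkoxy boronic acid may protodeboronate faster than it transmetalates. Insertion into the electron-rich 5,7-dialkoxy-8-alkylchromone may be sluggish. Facial selectivity may be poor, or the product may open by retro-oxa-Michael reaction.
- Fallback, from 12 and 16 back to 20, by the chalcone route: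
  - Bromide 16 is lithiated (n-BuLi, THF, −78 °C, via 17) and formylated with DMF to 2,4-bis(methoxymethoxy)benzaldehyde F6.
  - Claisen–Schmidt condensation of F6 with 12 (KOH, EtOH, rt) gives the (E)-2'-hydroxychalcone F7.
  - Oxa-Michael cyclisation (NaOAc, EtOH, reflux) gives 20 together with its (2R)-epimer F8.
  - Because the side chain is chiral, the two are diastereomers and can be separated by preparative HPLC. The unwanted epimer is returned to the same equilibrating conditions.

**Further compounds**
F1 | step 3 | 1,3,5-tris(methoxymethoxy)benzene | COCOc1cc(OCOC)cc(OCOC)c1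
F2 | step 3 | (2S,3S)-3-methyl-2-prenyl-1-[2,4,6-tris(methoxymethoxy)phenyl]butane-1,4-diol, C1 epimers | CC(C)=CC[C@H](C(O)c1c(OCOC)cc(OCOC)cc1OCOC)[C@H](C)CO
F3 | step 3 | (3S,4S)-4-methyl-3-prenyl-2-[2,4,6-tris(methoxymethoxy)phenyl]tetrahydrofuran, C2 epimers | CC(C)=CC[C@H](C1c2c(OCOC)cc(OCOC)cc2OCOC)[C@H](C)CO1
F4 | step 3 | 1-{2,4,6-tris(methoxymethoxy)-3-[(3S,4S)-4-methyl-3-prenyltetrahydrofuran-2-yl]phenyl}ethanone | CC(C)=CC[C@H](C1c2c(OCOC)cc(OCOC)c(C(C)=O)c2OCOC)[C@H](C)CO1
F5 | step 4 | C1''-phenylsulfanyl derivative of 10, C1'' epimers | CC(C)=CC[C@H](C(Sc1ccccc1)c1c(O)cc(O)c(C(C)=O)c1O)[C@H](C)CO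
F6 | step 11 | 2,4-bis(methoxymethoxy)benzaldehyde | COCOc1ccc(C=O)c(OCOC)c1
F7 | step 11 | (E)-2'-hydroxychalcone from 12 and F6 | CC(C)=CC[C@H](Cc1c(OCOC)cc(OCOC)c(C(=O)/C=C/c2ccc(OCOC)cc2OCOC)c1O)[C@H](C)CO[Si](C)(C)C(C)(C)C
F8 | step 11 | (2R)-epimer of 20 | CC(C)=CC[C@H](Cc1c(OCOC)cc(OCOC)c2c1O[C@@H](c1ccc(OCOC)cc1OCOC)CC2=O)[C@H](C)CO[Si](C)(C)C(C)(C)C
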